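## Retrosynthetic overview

1. The target is reached from the C2-symmetric bis[(2S,4R)-5-hydroxy-6,7-dimethoxyflavan-4-yl] ether by methylating one of its two homotopic 5-hydroxyls; that diol comes from the corresponding 5,5'-diallyl ether.
2. The pyran rings C and C' are closed last and together (O1–C2 and O1'–C2') by a double Mitsunobu reaction with inversion of (R)-carbinols from a catalyst-controlled transfer hydrogenation; C4 and C4' are then brought to 2,4-trans by acid equilibration of the symmetric ether.
3. Key disconnection at C3–C4 and C3'–C4'. In the target, C4 and C4' each carry the bridging oxygen and a ring A carbon (C4a, C4a') whose ortho neighbour (C8a, C8a') bears O1 or O1'. Joining O1 to C4' and O1' to C4 gives the bicyclic bis-acetal of a salicylaldehyde anhydro dimer (a 6,12-epoxydibenzo[b,f][1,5]dioxocin, two 1,3-dioxin rings sharing the bridging oxygen), which is opened twice by the silyl enol ether of acetophenone.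
4. The bis-acetal comes from dehydrative dimerisation of 6-allyloxy-2-hydroxy-4,5-dimethoxybenzaldehyde, made from 3,4,5-trimethoxyphenol by ortho-formylation and a chelation-directed exchange of the ortho methyl ether for allyl.
5. Ring order: rings A and A' come from the phenol; the two dioxin rings are made and then opened in the key step; rings C and C' are formed last.

Key step: step 8

Remark: 8 is racemic (one enantiomer is drawn); for 11 to 17 the SMILES leave the centres that are not yet fixed undefined, because these compounds are carried as stereoisomer mixtures.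

## Route

Step 1
Reactants: 1 3,4,5-trimethoxyphenol
Product: 2 2-hydroxy-4,5,6-trimethoxybenzaldehyde
Conditions: MgCl2, Et3N, (CH2O)n, MeCN, reflux; aq. HCl
Reagents that add atoms: paraformaldehyde (as formaldehyde), C=O
Why: Magnesium-mediated ortho-formylation of a phenol (Casnati–Skattebøl reaction): the magnesium phenoxide delivers formaldehyde to the ortho carbon and a second formaldehyde oxidises the hydroxymethyl group to the aldehyde, the two ortho positions of 1 being equivalent and the para position blocked.

Step 2
Reactants: 2 2-hydroxy-4,5,6-trimethoxybenzaldehyde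
Product: 3 2-formyl-3,4,5-trimethoxyphenyl pivalate
Conditions: PivCl, Et3N, DMAP (cat.), CH2Cl2, 0 °C → rt
Reagents that add atoms: pivaloyl chloride, CC(C)(C)C(=O)Cl
Why: DMAP-catalysed acylation of the only hydroxyl: the hindered pivalate masks the oxygen that becomes O1, survives BCl3 and carbonate, and thereby fixes which of the two oxygens flanking the formyl group is later allylated.

Step 3
Reactants: 3 2-formyl-3,4,5-trimethoxyphenyl pivalate
Product: 5 2-formyl-3-hydroxy-4,5-dimethoxyphenyl pivalate, via aryloxydichloroborane chelate 4 (not isolated)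
Conditions: BCl3 (1.5 equiv), CH2Cl2, −78 → 0 °C; H2O
Reagents that add atoms: none
Why: Chelation-directed aryl methyl ether cleavage: BCl3 bound to the aldehyde oxygen bridges to the ortho methoxy oxygen and chloride removes that methyl group only, the 4- and 5-methoxy groups lacking the chelate and the ester being inert at low temperature.

Step 4
Reactants: 5 2-formyl-3-hydroxy-4,5-dimethoxyphenyl pivalate
Product: 6 3-allyloxy-2-formyl-4,5-dimethoxyphenyl pivalate
Conditions: allyl bromide, K2CO3, DMF, rt
Reagents that add atoms: allyl bromide, C=CCBr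
Why: Williamson etherification of the only free phenol; acyl migration is excluded because the two oxygens are meta to each other and the pivalate is too hindered for intermolecular transfer.

Step 5
Reactants: 6 3-allyloxy-2-formyl-4,5-dimethoxyphenyl pivalate
Product: 7 6-allyloxy-2-hydroxy-4,5-dimethoxybenzaldehyde
Conditions: NaOMe, MeOH, 0 °C → rt; AcOH
Reagents that add atoms: none
Why: Methanolysis (transesterification) of an aryl ester activated by the ortho formyl group, under conditions to which the non-enolisable aldehyde and the allyl ether are inert.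

Step 6
Reactants: 7 6-allyloxy-2-hydroxy-4,5-dimethoxybenzaldehyde (two molecules)
Product: 8 rac-(6S,12S)-1,7-bis(allyloxy)-2,3,8,9-tetramethoxy-6H,12H-6,12-epoxydibenzo[b,f][1,5]dioxocin (anhydro dimer of 7)
Conditions: TsOH·H2O (cat.), toluene, reflux, Dean–Stark trap
Reagents that add atoms: none
Why: Acid-catalysed dehydrative acetalisation, the anhydro-dimerisation known for salicylaldehyde: each phenol adds to the protonated carbonyl of the partner and the two hemiacetal hydroxyls condense to the bridging oxygen while water is removed azeotropically, and the bicyclo[3.3.1] frame links the two new bridgehead centres so that only the racemic C2-symmetric bis-acetal can form.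

Step 7
Reactants: 9 acetophenone
Product: 10 1-phenyl-1-(trimethylsilyloxy)ethene
Conditions: TMSOTf, Et3N, CH2Cl2, 0 °C
Reagents that add atoms: trimethylsilyl trifluoromethanesulfonate, C[Si](C)(C)OS(=O)(=O)C(F)(F)F
Why: Soft enolisation: TMSOTf activates the carbonyl oxygen and Et3N removes a methyl proton, giving the silyl enol ether of the only enolisable position.

Step 8
Reactants: 8 anhydro dimer; 10 1-phenyl-1-(trimethylsilyloxy)ethene (3 equiv)
Product: 13 3,3'-oxybis[3-(6-allyloxy-2-hydroxy-4,5-dimethoxyphenyl)-1-phenylpropan-1-one] (racemic (R*,R*) pair plus meso isomer), via benzodioxin mono-adduct 11 (not isolated), via bis(trimethylsilyl) ether 12 (not isolated)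
Conditions: TMSOTf (0.2 equiv), 2,6-di-tert-butyl-4-methylpyridine, CH2Cl2, −78 °C; Et3N; then MeOH/aq. NaHCO3, 0 °C
Reagents that add atoms: none
Why: Proposed new method: TMSOTf silylates an aryloxy oxygen of 8, the C6–O5 bond ionises to a cyclic oxocarbenium ion (a 1,3-benzodioxin-4-ylium) stabilised by the bridging oxygen and by the o,o,p-trioxygenated aryl ring, enol silane 10 adds to give 11, and the remaining acetal carbon reacts in the same way, so that C3–C4 and C3'–C4' are formed, the bridging oxygen stays between C4 and C4', and the two expelled oxygens (the later O1 and O1') end as aryl silyl ethers in 12 while TMSOTf is regenerated. The closest known reactions are the Mukaiyama-type substitution of acetals by enol silanes under catalytic TMSOTf and the Lewis-acid opening of 4H-1,3-benzodioxins at the aryloxy–acetal bond. No ring is closed in this step; both 1,3-dioxin rings of the bicycle are opened. The new stereocentres C4 and C4' are not controlled (the first addition is to a cyclic and the second to an acyclic oxocarbenium ion, and 8 is racemic), which the route tolerates because both centres are equilibrated in step 11 and C2 and C2' are set by the catalyst of step 9. The selectivity needed is cleavage of the two aryloxy–carbon bonds and not of the bridging C–O bonds, and the bicyclo[3.3.1] frame secures it: each aryloxy bond stands nearly perpendicular to the aryl ring on the same carbon and anti to a lone pair of the bridging oxygen, whereas the bridging C–O bonds lie close to the aryl planes, and the aryl silyl ether is the better leaving group. Low temperature, a hindered pyridine base and an excess of the nucleophilic enol silane are there to outrun Friedel–Crafts attack of the free aryl CH and re-ionisation of the doubly benzylic product ether, and the phenols stay silylated until the basic work-up so that they cannot add to the new ketones.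

Step 9
Reactants: 13 bis(β-alkoxy ketone) ether
Product: 15 (1R,1'R)-3,3'-oxybis[3-(6-allyloxy-2-hydroxy-4,5-dimethoxyphenyl)-1-phenylpropan-1-ol] (three diastereomers at the ether carbons), via mono-alcohol 14 (not isolated)
Conditions: RuCl(p-cymene)[(R,R)-TsDPEN] (cat.), HCO2H/Et3N (1:5), DMF, 30 °C
Reagents that add atoms: none
Why: Noyori–Ikariya asymmetric transfer hydrogenation of aryl alkyl ketones: the (R,R)-catalyst delivers hydride to the face that gives the (R)-carbinol at each PhC(O)CH2 unit whatever the configuration of the β-carbon (catalyst control), and the amine-rich formate medium avoids acid that would ionise the benzylic ether or dehydrate the hemiketal form.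

Step 10
Reactants: 15 diol
Product: 17 bis[(2S)-5-allyloxy-6,7-dimethoxyflavan-4-yl] ether (mixture of C4 and C4' epimers), via mono-cyclised flavan 16 (not isolated)
Conditions: PPh3, DIAD, THF, 0 °C → rt
Reagents that add atoms: none
Why: Twofold intramolecular Mitsunobu etherification: each phenol (O1, O1') displaces the activated benzylic hydroxyl of its own chain in a 6-exo-tet SN2 closure with inversion, which turns the (R)-carbinols into (2S) and (2'S) and closes rings C and C'.

Step 11
Reactants: 17 bis-flavanyl ether (epimer mixture)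
Product: 18 bis[(2S,4R)-5-allyloxy-6,7-dimethoxyflavan-4-yl] ether
Conditions: PPTS (cat.), 4 Å molecular sieves, CH2Cl2, rt
Reagents that add atoms: none
Why: Acid-catalysed SN1 epimerisation of 4-alkoxyflavan centres: each C4–O bond ionises to the flavan-4-yl cation stabilised by O1, O5 and O7 and recloses anti to the 2-phenyl group, the 4-oxygen ending pseudo-axial to avoid the peri 5-allyloxy group (thermodynamic 2,4-trans), and because both halves are constitutionally identical and both (2S), ionisation and return can only change C4 and C4'.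

Step 12
Reactants: 18 diallyl ether
Product: 20 bis[(2S,4R)-5-hydroxy-6,7-dimethoxyflavan-4-yl] ether, via mono-phenol 19 (not isolated)
Conditions: Pd(PPh3)4 (cat.), morpholine, THF, rt
Reagents that add atoms: none
Why: Tsuji–Trost deallylation: zerovalent palladium ionises both aryl allyl ethers to phenoxides and π-allyl complexes that morpholine intercepts, under non-acidic conditions that leave the bis-benzylic ether and all four stereocentres untouched.

Step 13
Reactants: 20 C2-symmetric diol
Product: 21 beilschmieflavonoid B
Conditions: MeI (1 equiv), K2CO3, acetone, rt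
Reagents that add atoms: iodomethane, CI
Why: Williamson methylation of one of two homotopic phenols: any single methylation of the C2-symmetric diol gives the same compound, so about one equivalent of MeI should give the mono-ether as the main component of a statistical mixture, with recovered 20 recycled and the dimethyl ether separated.

## Compound list

1 | 3,4,5-trimethoxyphenol | COc1cc(O)cc(OC)c1OC | starting material
2 | 2-hydroxy-4,5,6-trimethoxybenzaldehyde | COc1cc(O)c(C=O)c(OC)c1OC | intermediate
3 | 2-formyl-3,4,5-trimethoxyphenyl pivalate | COc1cc(OC(=O)C(C)(C)C)c(C=O)c(OC)c1OC | intermediate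
4 | dichloro[2-formyl-5,6-dimethoxy-3-(pivaloyloxy)phenoxy]borane (carbonyl-chelated) | COc1cc(OC(=O)C(C)(C)C)c(C=O)c(OB(Cl)Cl)c1OC | intermediate
5 | 2-formyl-3-hydroxy-4,5-dimethoxyphenyl pivalate | COc1cc(OC(=O)C(C)(C)C)c(C=O)c(O)c1OC | intermediate
6 | 3-allyloxy-2-formyl-4,5-dimethoxyphenyl pivalate | COc1cc(OC(=O)C(C)(C)C)c(C=O)c(OCC=C)c1OC | intermediate
7 | 6-allyloxy-2-hydroxy-4,5-dimethoxybenzaldehyde | COc1cc(O)c(C=O)c(OCC=C)c1OC | intermediate
8 | rac-(6S,12S)-1,7-bis(allyloxy)-2,3,8,9-tetramethoxy-6H,12H-6,12-epoxydibenzo[b,f][1,5]dioxocin | O1[C@H]2c3c(O[C@@H]1c4c(O2)cc(OC)c(OC)c4OCC=C)cc(OC)c(OC)c3OCC=C | intermediate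
9 | acetophenone | CC(=O)c1ccccc1 | starting material
10 | 1-phenyl-1-(trimethylsilyloxy)ethene | C=C(O[Si](C)(C)C)c1ccccc1 | intermediate
11 | 5-allyloxy-2-[6-allyloxy-4,5-dimethoxy-2-(trimethylsilyloxy)phenyl]-6,7-dimethoxy-4-(2-oxo-2-phenylethyl)-4H-1,3-benzodioxin (stereoisomer mixture) | O=C(c1ccccc1)CC2OC(c4c(O[Si](C)(C)C)cc(OC)c(OC)c4OCC=C)Oc3cc(OC)c(OC)c(OCC=C)c32 | intermediate
12 | 3,3'-oxybis{3-[6-allyloxy-4,5-dimethoxy-2-(trimethylsilyloxy)phenyl]-1-phenylpropan-1-one} (stereoisomer mixture) | O=C(c1ccccc1)CC(OC(CC(=O)c1ccccc1)c1c(O[Si](C)(C)C)cc(OC)c(OC)c1OCC=C)c1c(O[Si](C)(C)C)cc(OC)c(OC)c1OCC=C | intermediate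
13 | 3,3'-oxybis[3-(6-allyloxy-2-hydroxy-4,5-dimethoxyphenyl)-1-phenylpropan-1-one] (racemic (R*,R*) pair plus meso isomer) | O=C(c1ccccc1)CC(OC(CC(=O)c1ccccc1)c1c(O)cc(OC)c(OC)c1OCC=C)c1c(O)cc(OC)c(OC)c1OCC=C | intermediate
14 | 3-(6-allyloxy-2-hydroxy-4,5-dimethoxyphenyl)-3-[(3R)-1-(6-allyloxy-2-hydroxy-4,5-dimethoxyphenyl)-3-hydroxy-3-phenylpropoxy]-1-phenylpropan-1-one (epimer mixture at the ether carbons) | O=C(c1ccccc1)CC(OC(C[C@@H](O)c1ccccc1)c1c(O)cc(OC)c(OC)c1OCC=C)c1c(O)cc(OC)c(OC)c1OCC=C | intermediate
15 | (1R,1'R)-3,3'-oxybis[3-(6-allyloxy-2-hydroxy-4,5-dimethoxyphenyl)-1-phenylpropan-1-ol] (epimer mixture at the ether carbons) | O[C@H](CC(OC(C[C@@H](O)c1ccccc1)c1c(O)cc(OC)c(OC)c1OCC=C)c1c(O)cc(OC)c(OC)c1OCC=C)c1ccccc1 | intermediate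
16 | (2S)-5-allyloxy-4-[(3R)-1-(6-allyloxy-2-hydroxy-4,5-dimethoxyphenyl)-3-hydroxy-3-phenylpropoxy]-6,7-dimethoxyflavan (epimer mixture at the ether carbons) | COc1cc2c(c(OCC=C)c1OC)C(OC(C[C@@H](O)c1ccccc1)c1c(O)cc(OC)c(OC)c1OCC=C)C[C@@H](c1ccccc1)O2 | intermediate
17 | bis[(2S)-5-allyloxy-6,7-dimethoxyflavan-4-yl] ether (C4 and C4' epimer mixture) | COc1cc2c(c(OCC=C)c1OC)C(OC1C[C@@H](c3ccccc3)Oc3cc(OC)c(OC)c(OCC=C)c31)C[C@@H](c1ccccc1)O2 | intermediate
18 | bis[(2S,4R)-5-allyloxy-6,7-dimethoxyflavan-4-yl] ether | COc1cc2c(c(OCC=C)c1OC)[C@H](O[C@@H]1C[C@@H](c3ccccc3)Oc3cc(OC)c(OC)c(OCC=C)c31)C[C@@H](c1ccccc1)O2 | intermediate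
19 | (2S,4R)-5-allyloxy-6,7-dimethoxyflavan-4-yl (2S,4R)-5-hydroxy-6,7-dimethoxyflavan-4-yl ether | COc1cc2c(c(O)c1OC)[C@H](O[C@@H]1C[C@@H](c3ccccc3)Oc3cc(OC)c(OC)c(OCC=C)c31)C[C@@H](c1ccccc1)O2 | intermediate
20 | bis[(2S,4R)-5-hydroxy-6,7-dimethoxyflavan-4-yl] ether | COc1cc2c(c(O)c1OC)[C@H](O[C@@H]1C[C@@H](c3ccccc3)Oc3cc(OC)c(OC)c(O)c31)C[C@@H](c1ccccc1)O2 | intermediate
21 | beilschmieflavonoid B, (2S,4R)-5-hydroxy-6,7-dimethoxyflavan-4-yl (2S,4R)-5,6,7-trimethoxyflavan-4-yl ether | COc1cc2c(c(O)c1OC)[C@H](O[C@@H]1C[C@@H](c3ccccc3)Oc3cc(OC)c(OC)c(OC)c31)C[C@@H](c1ccccc1)O2 | target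

## Step count and risks

Total step count: 13 (12 in the main line plus 1 for the enol silane).
Longest linear sequence: 12 steps (1 to 21 through steps 1–6 and 8–13).

Steps most likely to fail:

**Step 8 (key step).** The Lewis acid may break the bridging C–O bonds in place of the aryloxy bonds, which would return aldehyde-derived fragments and plain aldol products. The doubly benzylic product ether may also re-ionise and be lost to chalcone- or flavylium-type material, or the cations may be captured by the free aryl CH. The fallback uses known reactions only, sets out from 7 and 9 and comes back at 18. Claisen–Schmidt condensation of 7 with 9 (KOH, EtOH) should give (E)-3-(6-allyloxy-2-hydroxy-4,5-dimethoxyphenyl)-1-phenylprop-2-en-1-one F1. Transfer hydrogenation with RuCl(p-cymene)[(R,R)-TsDPEN] and HCO2Na, which reduces first the C=C and then the C=O bond of a chalcone, should give (R)-3-(6-allyloxy-2-hydroxy-4,5-dimethoxyphenyl)-1-phenylpropan-1-ol F2. Mitsunobu closure with inversion gives (2S)-5-allyloxy-6,7-dimethoxyflavan F3. Benzylic oxidation at C4 with DDQ in wet CH2Cl2, water capturing the cation anti to the phenyl group, gives (2S,4R)-5-allyloxy-6,7-dimethoxyflavan-4-ol F4. Acid-catalysed dehydrative etherification of two molecules of F4 (PPTS, 4 Å molecular sieves) then gives 18. In this variant the bridging oxygen is made by the ether formation and not carried over from the bis-acetal.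

**Step 11.** Under acid the flavan-4-yl cation may be captured irreversibly by the free aryl carbon C8 of another molecule (C–C linked dimers), or it may lose a proton to a flav-3-ene faster than the ether equilibrates. The fallback sets out from 17 and comes back at 18; it erases and rebuilds the C4 centres on the monomer instead of epimerising the intact ether. Hydrolysis (AcOH/H2O/THF), where water outcompetes carbon nucleophiles, gives (2S)-5-allyloxy-6,7-dimethoxyflavan-4-ol as a C4 epimer mixture F5. Dess–Martin oxidation gives (2S)-5-allyloxy-6,7-dimethoxyflavan-4-one F6. NaBH4 reduction gives the cis alcohol (2S,4S)-5-allyloxy-6,7-dimethoxyflavan-4-ol F7. Mitsunobu inversion with 4-nitrobenzoic acid gives (2S,4R)-5-allyloxy-6,7-dimethoxyflavan-4-yl 4-nitrobenzoate F8. Methanolysis (K2CO3, MeOH) gives (2S,4R)-5-allyloxy-6,7-dimethoxyflavan-4-ol F4, and a short, cold dehydrative etherification of this single trans alcohol (PPTS, 4 Å molecular sieves) leads to 18 under kinetic control.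

**Step 6.** Azeotropic removal of water may not pull the equilibrium to the bis-acetal of this push–pull stabilised aldehyde, and the acid may cause alkylation of the electron-rich ring by the protonated aldehyde, leading to oligomers. The fallback sets out from 7 and comes back at 8; it replaces protic dehydration by silyl-transfer acetalisation. Silylation of 7 with hexamethyldisilazane gives 6-allyloxy-4,5-dimethoxy-2-(trimethylsilyloxy)benzaldehyde F9. With catalytic TMSOTf in CH2Cl2 at low temperature (Noyori acetalisation conditions) F9 should dimerise to 8 with loss of hexamethyldisiloxane, the Si–O–Si bond being the driving force in place of water removal; the solution of 8 could then be treated directly with 10.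

## Further compounds

F1 | step 8 | (E)-3-(6-allyloxy-2-hydroxy-4,5-dimethoxyphenyl)-1-phenylprop-2-en-1-one | O=C(/C=C/c1c(O)cc(OC)c(OC)c1OCC=C)c1ccccc1
F2 | step 8 | (R)-3-(6-allyloxy-2-hydroxy-4,5-dimethoxyphenyl)-1-phenylpropan-1-ol | O[C@H](CCc1c(O)cc(OC)c(OC)c1OCC=C)c1ccccc1
F3 | step 8 | (2S)-5-allyloxy-6,7-dimethoxyflavan | COc1cc2c(c(OCC=C)c1OC)CC[C@@H](c1ccccc1)O2
F4 | step 8 | (2S,4R)-5-allyloxy-6,7-dimethoxyflavan-4-ol | COc1cc2c(c(OCC=C)c1OC)[C@H](O)C[C@@H](c1ccccc1)O2
F5 | step 11 | (2S)-5-allyloxy-6,7-dimethoxyflavan-4-ol (C4 epimer mixture) | COc1cc2c(c(OCC=C)c1OC)C(O)C[C@@H](c1ccccc1)O2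
F6 | step 11 | (2S)-5-allyloxy-6,7-dimethoxyflavan-4-one | COc1cc2c(c(OCC=C)c1OC)C(=O)C[C@@H](c1ccccc1)O2
F7 | step 11 | (2S,4S)-5-allyloxy-6,7-dimethoxyflavan-4-ol | COc1cc2c(c(OCC=C)c1OC)[C@@H](O)C[C@@H](c1ccccc1)O2
F8 | step 11 | (2S,4R)-5-allyloxy-6,7-dimethoxyflavan-4-yl 4-nitrobenzoate | COc1cc2c(c(OCC=C)c1OC)[C@H](OC(=O)c1ccc(cc1)[N+](=O)[O-])C[C@@H](c1ccccc1)O2
F9 | step 6 | 6-allyloxy-4,5-dimethoxy-2-(trimethylsilyloxy)benzaldehyde | COc1cc(O[Si](C)(C)C)c(C=O)c(OCC=C)c1OC
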